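## The problem

Compound 17 is a 5-deoxyisoflavone. Its chromone (benzo ring A with a single 7-hydroxyl, pyranone ring C) carries at C3 the C5' carbon of a 7'-methoxy-8'-hydroxy-2',2'-dimethyl-2H-chromene (benzo ring B, dimethylpyran ring D).

- There is no stereocentre, so the task is one of regiochemistry and chemoselectivity only.
- Ring B is pentasubstituted. The inter-ring bond C3–C5' lies between the chromone carbonyl and the peri vinyl C4'–H of ring D, so a late coupling at this bond is hindered.
- Ring A has no 5-hydroxyl. The carbonyl must therefore be placed para to nothing and meta to the 7-oxygen by design, not by the symmetry of a phloroglucinol.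
- Three groups limit the reagents: the styrenyl C3'=C4' alkene of ring D (strong acid, electrophilic oxidants, hydrogenation), the catechol monoether of ring B (oxidation to an ortho-quinone) and chromone C2 (ring opening by hard nucleophiles).
- The enabling feature is that O1 and C4 of ring C sit on the adjacent ring A carbons C8a and C4a. This is the pattern left when an aryne takes up an oxygen nucleophile and an acyl electrophile.
- C2–C3(aryl)–C4 is then a formyl arylacetate, and the vacant C5 beside C4a can hold a removable electron-withdrawing group that tells the aryne which end takes the oxygen.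

## Retrosynthesis

**17 from 16.** The two O–CH2 bonds of the methoxymethyl ethers are cut last. One mild acid treatment frees both phenols. Benzyl ethers would need hydrogenolysis beside the ring D alkene, and silyl ethers would not survive the fluoride of the key step.

**16 from 15.** The C5–H bond is traced back to a C5–O triflate. The triflate is a traceless control element, costing one step but fixing the regiochemistry of ring C. The forward reaction must cleave the C–O bond without reducing either alkene.

**15 from 13 and 8 (through aryne 14).** Ring C is opened at O1–C8a and C4–C4a.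
- Cutting C3–C5' instead (cross-coupling) would form the most hindered bond of the molecule last and needs a halide or boron on ring B where only a formyl group is easy to place.
- Cutting C4–C4a alone (acylation of a resorcinol by an arylacetic acid) needs strong Lewis acid beside ring D.
- The chosen cut gives 13, which holds every atom of rings B and D plus C2, C3 and C4, and 8, a symmetric benzene.
- The forward step asks for O-arylation of an enolate, the correct orientation on the aryne, and acyl capture by the aryl anion.

**13 from 12.** The C3–C5' and C2–C3 bonds are cut together: an aromatic aldehyde and a diazoacetate combine with 1,2-aryl shift. The aldehyde carbon becomes C2 and the diazo carbon becomes C3. The classical neighbour (arylacetate plus formate ester) needs three further steps to homologate the aldehyde.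

**12 from 11, 10 and 9.** Ring D is opened at C4'–C4a' and O1'–C2' (aryl propargyl ether Claisen cascade). The formyl group deactivates the ring toward enal condensations, whereas the Claisen route is indifferent to it. Only one ortho position is free, so the ring fusion is unambiguous. The propargyl ether 11 comes from 10, and 10 from 3,4-dihydroxy-5-methoxybenzaldehyde 9 by alkylation of the more acidic 4-hydroxyl.

**8 from 7, 5, 4 and 1.** The acetal of 8 is cut to phenol 7. The C5–O bond of 7 is cut to a C–H bond of 5, whose only unhindered C–H is C5. The triflates of 5 go back to diol 4, and the C–Si bond of 4 to the bromide of 2-bromoresorcinol 1 (retro-Brook shift). A route from phloroglucinol would need a statistical mono-protection and a C-silylation of uncertain position. Here symmetry and sterics decide both.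

## Roads not taken

**Alternative 1:** Ring C is cut at C2–C3 with transfer of the formyl oxygen to C4, leading back to the ortho-alkynylaryl formate A1. In the forward step In(OTf)3 or triflic acid in hexafluoroisopropanol would induce an alkyne–carbonyl metathesis: the alkyne carbon bearing ring B attacks the formate carbon, an oxete forms and opens, and the 7-O-silyl 8'-O-acetyl isoflavone A2 results.
- Merits: the step is an isomerisation, the union is a Sonogashira coupling, and ring A needs no spectator group, which saves the reduction step of the chosen plan.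
- Weak points: an ester carbonyl is a poor partner for this metathesis and aryl formates lose the formyl group readily under acid. Ortho-alkynylaryl esters also tend to close 5-endo through oxygen to benzofurans with acyl migration. Strong acid in a highly ionising solvent threatens the ring D alkene, which the acetyl group on ring B only partly offsets. Two different protecting groups remain on A2.
- Comparison: both plans go beyond known chemistry in the key step. Alternative 1 would be shorter at the end. The chosen plan keeps ring D under basic fluoride conditions and rests its regiochemistry on the well-understood polarisation of a 3-substituted aryne.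

**Alternative 2:** The C3–C5' bond and the O1–C2 bond are cut, giving the free chromenol A3 and the enaminone A4. PhI(OAc)2 in hexafluoroisopropanol would oxidise A3, the enaminone alpha carbon would bond para to the phenol, and the ring A phenol would close ring C with loss of the amine to give A5.
- Merits: this is the shortest route. Both partners are two or three steps from commercial material, nothing is prefunctionalised, and A5 needs a single deprotection. In step count it is clearly better than the chosen plan.
- Weak points: a 2-methoxyphenol is oxidised by hypervalent iodine preferentially at the ortho carbon bearing the methoxy group (ortho-quinone monoketal). The para carbon is the hindered one beside the ring fusion. The enaminone, its own phenol and the ring D alkene are all oxidisable.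
- Comparison: the chosen plan is longer, but every position is fixed by a group already in place and no oxidant touches the electron-rich rings.

**Alternative 3:** Ring C is cut at C4–C4a and C3–C4 with carbon monoxide as C4, leading to the ortho-iodoaryl (Z)-styryl ether A6. Zerovalent palladium from Pd(OAc)2 and 1,3-bis(diphenylphosphino)propane would insert into the C–I bond, CO insertion would give the aroyl complex, and 6-endo acylpalladation with beta-hydride elimination would give A7, which is identical with 16.
- Merits: carbonylative annulation of ortho-iodophenol derivatives is an established family. A7 is reached without a triflate detour, one step fewer after the key step.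
- Weak points: only the (Z)-enol ether places the C3 hydrogen syn to palladium after insertion, so A6 must be made geometrically pure with the iodide intact. Direct cyclisation without CO (5-exo Heck) competes. 6-endo acylpalladation of a 1,2-disubstituted enol ether is itself unproven.
- Comparison: the end game is shorter, but A6 costs extra steps on the ring B side, so the overall count is similar. The chosen plan closes the ring by a polar, metal-free step whose orientation is set by the triflate.

Key step: step 9

## Route

Assumption: 13 is drawn as its hydrogen-bonded (Z)-enol; any aldehyde tautomer present gives the same cesium enolate in step 9.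

Step 1
Reactants: 1 2-bromobenzene-1,3-diol
Product: 4 2-(trimethylsilyl)benzene-1,3-diol, via 2-bromo-1,3-bis(trimethylsilyloxy)benzene 2 (not isolated), via lithium 3-(trimethylsilyloxy)-2-(trimethylsilyl)phenolate 3 (not isolated)
Conditions: (Me3Si)2NH, THF, reflux; evaporate; n-BuLi, THF, −78 °C to rt; aq. NH4Cl, then K2CO3 (cat.), MeOH, 0 °C
Reagents that add atoms: hexamethyldisilazane, C[Si](C)(C)N[Si](C)(C)C
Why: O-silylation and bromine–lithium exchange give an aryllithium flanked by two silyl ethers, which undergoes the 1,3 O-to-C silyl shift (retro-Brook rearrangement), the standard entry to ortho-silyl phenols; mild methanolysis then cleaves the remaining O–Si bond and leaves the C–Si bond alone.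

Step 2
Reactants: 4 2-(trimethylsilyl)benzene-1,3-diol
Product: 5 2-(trimethylsilyl)-1,3-phenylene bis(trifluoromethanesulfonate)
Conditions: Tf2O, pyridine, CH2Cl2, 0 °C
Reagents that add atoms: trifluoromethanesulfonic anhydride, O=S(=O)(OS(=O)(=O)C(F)(F)F)C(F)(F)F
Why: O-sulfonylation of both phenols; converting the donor hydroxyls into triflates also makes the arylsilane robust toward protodesilylation.

Step 3
Reactants: 5 2-(trimethylsilyl)-1,3-phenylene bis(trifluoromethanesulfonate)
Product: 7 5-hydroxy-2-(trimethylsilyl)-1,3-phenylene bis(trifluoromethanesulfonate), via 5-(pinacolboryl)-2-(trimethylsilyl)-1,3-phenylene bis(trifluoromethanesulfonate) 6 (not isolated)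
Conditions: [Ir(OMe)(cod)]2 (cat.), 4,4'-di-tert-butyl-2,2'-bipyridine, B2pin2, THF, 80 °C; evaporate; KHSO5 (as 2KHSO5·KHSO4·K2SO4), acetone/H2O, rt
Reagents that add atoms: potassium peroxymonosulfate, [K+].[O-]S(=O)(=O)OO; bis(pinacolato)diboron, CC1(C)OB(OC1(C)C)B1OC(C)(C)C(C)(C)O1 (boron stays in 6 only)
Why: Iridium-catalysed aromatic C–H borylation is sterically governed and C5 is the only C–H without an ortho substituent; oxidation of the crude boronate with peroxymonosulfate is the established one-pot route to such phenols, and aryl triflates and arylsilanes should tolerate both stages.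

Step 4
Reactants: 7 5-hydroxy-2-(trimethylsilyl)-1,3-phenylene bis(trifluoromethanesulfonate)
Product: 8 5-(methoxymethoxy)-2-(trimethylsilyl)-1,3-phenylene bis(trifluoromethanesulfonate)
Conditions: MOMCl, iPr2NEt, CH2Cl2, 0 °C to rt
Reagents that add atoms: chloromethyl methyl ether, COCCl
Why: O-alkylation of an acidic phenol with an amine base (Williamson-type acetal formation); no fluoride or strong base is present, so the silyl triflate motif should stay intact.

Step 5
Reactants: 9 3,4-dihydroxy-5-methoxybenzaldehyde
Product: 10 3-hydroxy-5-methoxy-4-(methoxymethoxy)benzaldehyde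
Conditions: MOMCl (1.05 equiv), K2CO3 (1.1 equiv), acetone, 0 °C to rt
Reagents that add atoms: chloromethyl methyl ether, COCCl
Why: The 4-hydroxyl para to the formyl group is markedly more acidic than the 3-hydroxyl, so one equivalent of weak base and alkylating agent should alkylate it selectively (regioselective mono-O-alkylation as known for 3,4-dihydroxybenzaldehydes).

Step 6
Reactants: 10 3-hydroxy-5-methoxy-4-(methoxymethoxy)benzaldehyde
Product: 11 3-methoxy-4-(methoxymethoxy)-5-[(2-methylbut-3-yn-2-yl)oxy]benzaldehyde
Conditions: 3-chloro-3-methylbut-1-yne, DBU, CuCl2·2H2O (cat.), MeCN, 0 °C to rt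
Reagents that add atoms: 3-chloro-3-methylbut-1-yne, CC(C)(Cl)C#C
Why: Copper-catalysed O-propargylation of a phenol with a tertiary propargylic chloride; the only free hydroxyl reacts.

Step 7
Reactants: 11 3-methoxy-4-(methoxymethoxy)-5-[(2-methylbut-3-yn-2-yl)oxy]benzaldehyde
Product: 12 7-methoxy-8-(methoxymethoxy)-2,2-dimethyl-2H-chromene-5-carbaldehyde
Conditions: N,N-diethylaniline, 185 °C
Reagents that add atoms: none
Why: Aryl propargyl ether Claisen rearrangement, then enolisation, 1,5-hydrogen shift and oxa-6π electrocyclisation; only the ortho carbon next to the formyl-bearing carbon is free, so only the 5-formyl chromene can form.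

Step 8
Reactants: 12 7-methoxy-8-(methoxymethoxy)-2,2-dimethyl-2H-chromene-5-carbaldehyde
Product: 13 ethyl (2Z)-3-hydroxy-2-[7-methoxy-8-(methoxymethoxy)-2,2-dimethyl-2H-chromen-5-yl]prop-2-enoate
Conditions: ethyl diazoacetate, HBF4·OEt2 (10 mol %), CH2Cl2, −78 °C
Reagents that add atoms: ethyl diazoacetate, CCOC(=O)C=[N+]=[N-]
Why: Acid-catalysed addition of the diazoester to the aldehyde followed by 1,2-aryl shift with loss of N2, a homologation known to convert electron-rich aromatic aldehydes into 3-hydroxy-2-arylacrylates; the oxygen-rich aryl group should migrate in preference to hydride, and the product rests as the chelated (Z)-enol.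

Step 9
Reactants: 13 ethyl (2Z)-3-hydroxy-2-[7-methoxy-8-(methoxymethoxy)-2,2-dimethyl-2H-chromen-5-yl]prop-2-enoate; 8 5-(methoxymethoxy)-2-(trimethylsilyl)-1,3-phenylene bis(trifluoromethanesulfonate)
Product: 15 7-(methoxymethoxy)-3-[7-methoxy-8-(methoxymethoxy)-2,2-dimethyl-2H-chromen-5-yl]-4-oxo-4H-chromen-5-yl trifluoromethanesulfonate, via 5-(methoxymethoxy)-3-(triflyloxy)benzyne 14 (not isolated)
Conditions: CsF (4 equiv), THF, 65 °C, slow addition of 8
Reagents that add atoms: none
Why: Proposed new method: CsF deprotonates the enol of 13 to its cesium enolate and, by attack at silicon of 8, expels one of the two equivalent triflates to give aryne 14, in which the remaining triflate flanks the triple bond. The enolate oxygen should add to the aryne carbon remote from that triflate (future C8a), because the inductively withdrawing C–OTf group distorts the aryne and stabilises the negative charge developing on the adjacent carbon (future C4a). The aryl anion then attacks the ester carbonyl in a 6-exo-trig acyl substitution, ethoxide leaves, and ring C is closed as the chromone. The closest known reaction type is the fluoride-induced annulation of arynes with salicylate esters to xanthones (O-arylation, then intramolecular acyl capture), together with distal-selective nucleophilic additions to 3-(triflyloxy)arynes; the enol of a formyl ester has not been shown as the oxygen nucleophile. O- over C-arylation is expected because the enolate carbon is fully substituted and shielded by the ortho-substituted ring B. The chelated U-shaped enolate places the new aryloxy group cis to the ester, the geometry that ring closure needs. Ring closure must outrun protonation and loss of the second triflate from the aryl anion, which the intramolecular six-membered transition state should secure; the symmetric precursor allows only one aryne, and no stereocentre is formed.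

Step 10
Reactants: 15 7-(methoxymethoxy)-3-[7-methoxy-8-(methoxymethoxy)-2,2-dimethyl-2H-chromen-5-yl]-4-oxo-4H-chromen-5-yl trifluoromethanesulfonate
Product: 16 7-(methoxymethoxy)-3-[7-methoxy-8-(methoxymethoxy)-2,2-dimethyl-2H-chromen-5-yl]-4H-chromen-4-one
Conditions: Pd(OAc)2 (cat.), 1,3-bis(diphenylphosphino)propane, HCO2H, Et3N, DMF, 70 °C
Reagents that add atoms: none
Why: Palladium-catalysed transfer hydrogenolysis of an aryl triflate: zerovalent palladium inserts into the C5–O bond activated by the ortho carbonyl, formate exchange and decarboxylation give the aryl palladium hydride, and reductive elimination gives the arene; the homogeneous hydride is not expected to reduce the chromone or the ring D alkene.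

Step 11
Reactants: 16 7-(methoxymethoxy)-3-[7-methoxy-8-(methoxymethoxy)-2,2-dimethyl-2H-chromen-5-yl]-4H-chromen-4-one
Product: 17 7-hydroxy-3-(8-hydroxy-7-methoxy-2,2-dimethyl-2H-chromen-5-yl)-4H-chromen-4-one
Conditions: HCl (3 M aq.), MeOH, 45 °C
Reagents that add atoms: none
Why: Acid-catalysed acetal exchange in methanol removes both methoxymethyl ethers; dilute acid at mild temperature is routinely tolerated by 2,2-dimethyl-2H-chromenes and chromones.

## Compound list

1 | 2-bromobenzene-1,3-diol | Oc1cccc(O)c1Br | starting material
2 | 2-bromo-1,3-bis(trimethylsilyloxy)benzene | C[Si](C)(C)Oc1cccc(O[Si](C)(C)C)c1Br | intermediate (not isolated)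
3 | lithium 3-(trimethylsilyloxy)-2-(trimethylsilyl)phenolate | [Li+].[O-]c1cccc(O[Si](C)(C)C)c1[Si](C)(C)C | intermediate (not isolated)
4 | 2-(trimethylsilyl)benzene-1,3-diol | C[Si](C)(C)c1c(O)cccc1O | intermediate
5 | 2-(trimethylsilyl)-1,3-phenylene bis(trifluoromethanesulfonate) | C[Si](C)(C)c1c(OS(=O)(=O)C(F)(F)F)cccc1OS(=O)(=O)C(F)(F)F | intermediate
6 | 5-(4,4,5,5-tetramethyl-1,3,2-dioxaborolan-2-yl)-2-(trimethylsilyl)-1,3-phenylene bis(trifluoromethanesulfonate) | C[Si](C)(C)c1c(OS(=O)(=O)C(F)(F)F)cc(B2OC(C)(C)C(C)(C)O2)cc1OS(=O)(=O)C(F)(F)F | intermediate (not isolated)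
7 | 5-hydroxy-2-(trimethylsilyl)-1,3-phenylene bis(trifluoromethanesulfonate) | C[Si](C)(C)c1c(OS(=O)(=O)C(F)(F)F)cc(O)cc1OS(=O)(=O)C(F)(F)F | intermediate
8 | 5-(methoxymethoxy)-2-(trimethylsilyl)-1,3-phenylene bis(trifluoromethanesulfonate) | C[Si](C)(C)c1c(OS(=O)(=O)C(F)(F)F)cc(OCOC)cc1OS(=O)(=O)C(F)(F)F | intermediate
9 | 3,4-dihydroxy-5-methoxybenzaldehyde | COc1cc(C=O)cc(O)c1O | starting material
10 | 3-hydroxy-5-methoxy-4-(methoxymethoxy)benzaldehyde | COCOc1c(O)cc(C=O)cc1OC | intermediate
11 | 3-methoxy-4-(methoxymethoxy)-5-[(2-methylbut-3-yn-2-yl)oxy]benzaldehyde | COCOc1c(OC)cc(C=O)cc1OC(C)(C)C#C | intermediate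
12 | 7-methoxy-8-(methoxymethoxy)-2,2-dimethyl-2H-chromene-5-carbaldehyde | COCOc1c(OC)cc(C=O)c2c1OC(C)(C)C=C2 | intermediate
13 | ethyl (2Z)-3-hydroxy-2-[7-methoxy-8-(methoxymethoxy)-2,2-dimethyl-2H-chromen-5-yl]prop-2-enoate | CCOC(=O)/C(=C\O)c1cc(OC)c(OCOC)c2c1C=CC(C)(C)O2 | intermediate
14 | 5-(methoxymethoxy)-3-(trifluoromethanesulfonyloxy)-1,2-didehydrobenzene | COCOC1=CC#CC(OS(=O)(=O)C(F)(F)F)=C1 | intermediate (not isolated)
15 | 7-(methoxymethoxy)-3-[7-methoxy-8-(methoxymethoxy)-2,2-dimethyl-2H-chromen-5-yl]-4-oxo-4H-chromen-5-yl trifluoromethanesulfonate | COCOc1cc(OS(=O)(=O)C(F)(F)F)c2c(c1)occ(-c1cc(OC)c(OCOC)c3c1C=CC(C)(C)O3)c2=O | intermediate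
16 | 7-(methoxymethoxy)-3-[7-methoxy-8-(methoxymethoxy)-2,2-dimethyl-2H-chromen-5-yl]-4H-chromen-4-one | COCOc1ccc2c(c1)occ(-c1cc(OC)c(OCOC)c3c1C=CC(C)(C)O3)c2=O | intermediate
17 | 7-hydroxy-3-(8-hydroxy-7-methoxy-2,2-dimethyl-2H-chromen-5-yl)-4H-chromen-4-one | COc1cc(-c2coc3cc(O)ccc3c2=O)c2c(c1O)OC(C)(C)C=C2 | target

## Step count and least certain steps

Total step count: 11. Longest linear sequence: 7 steps (steps 5 to 11; the branch through steps 1 to 4 and 9 to 11 is equally long).

**Step 9 (key step, proposed new method).**
- What may go wrong: C-arylation of the ambident enolate followed by capture of the formyl group; loss of the second triflate from the ortho-triflyloxy aryl anion before ring closure; O-arylation through an extended enolate that leaves the aryloxy group trans to the ester, so the anion is only protonated; triflyl transfer from 8 to the enolate oxygen.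
- Fallback, by known chemistry only: the C3–C5' bond is made by Suzuki–Miyaura coupling, setting out from 11 and coming back at 16.
  - Baeyer–Villiger oxidation of 11 with mCPBA (the terminal alkyne is inert) should give 3-methoxy-4-(methoxymethoxy)-5-[(2-methylbut-3-yn-2-yl)oxy]phenyl formate F1. K2CO3 in methanol cleaves it to 3-methoxy-4-(methoxymethoxy)-5-[(2-methylbut-3-yn-2-yl)oxy]phenol F2.
  - Tf2O and pyridine give the aryl triflate F3. The Claisen cascade of step 7 then gives 7-methoxy-8-(methoxymethoxy)-2,2-dimethyl-2H-chromen-5-yl trifluoromethanesulfonate F4.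
  - Miyaura borylation (B2pin2, PdCl2(dppf), KOAc, dioxane, 80 °C) gives the pinacol boronate F5.
  - Separately, 1-(2,4-dihydroxyphenyl)ethanone F6 is protected at the non-chelated 4-hydroxyl (MOMCl, K2CO3) to 1-[2-hydroxy-4-(methoxymethoxy)phenyl]ethanone F7. N,N-dimethylformamide dimethyl acetal gives (E)-3-(dimethylamino)-1-[2-hydroxy-4-(methoxymethoxy)phenyl]prop-2-en-1-one F8, and iodine cyclises it to 3-iodo-7-(methoxymethoxy)-4H-chromen-4-one F9.
  - Coupling of F5 with F9 (Pd(PPh3)4, Na2CO3, DME/H2O, 80 °C) gives 16, which continues with step 11.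

**Step 8.**
- What may go wrong: hydride shift in place of aryl shift (giving the beta-keto ester series); acid-induced loss of the methoxymethyl ether or protonation of the ring D alkene.
- Fallback, setting out from 12 and coming back at 13: NaBH4 reduction gives [7-methoxy-8-(methoxymethoxy)-2,2-dimethyl-2H-chromen-5-yl]methanol F10. Methanesulfonyl chloride, Et3N and LiCl give 5-(chloromethyl)-7-methoxy-8-(methoxymethoxy)-2,2-dimethyl-2H-chromene F11. Palladium-catalysed ethoxycarbonylation (PdCl2(PPh3)2, CO, EtOH, K2CO3) gives ethyl 2-[7-methoxy-8-(methoxymethoxy)-2,2-dimethyl-2H-chromen-5-yl]acetate F12. Claisen condensation with ethyl formate and NaH in THF gives 13.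

**Step 10.**
- What may go wrong: conjugate reduction of the chromone or saturation of the ring D alkene by palladium hydride; S–O cleavage of the peri-activated triflate to the 5-phenol.
- Fallback without a hydride source, setting out from 15 and coming back at 16: Miyaura borylation of 15 (B2pin2, PdCl2(dppf), KOAc, dioxane) gives 7-(methoxymethoxy)-3-[7-methoxy-8-(methoxymethoxy)-2,2-dimethyl-2H-chromen-5-yl]-5-(4,4,5,5-tetramethyl-1,3,2-dioxaborolan-2-yl)-4H-chromen-4-one F13. Protodeboronation (AgNO3 cat., Et3N, EtOH/H2O, 80 °C) gives 16.

**Step 1.**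
- What may go wrong: protodesilylation of the doubly hydroxyl-activated arylsilane 4 during hydrolytic work-up or chromatography.
- Fallback that never frees the diol, setting out from 1 and coming back at 5: silylation with hexamethyldisilazane, n-BuLi and direct quench of the phenolate with Tf2O gives 3-(trimethylsilyloxy)-2-(trimethylsilyl)phenyl trifluoromethanesulfonate F14. Methanolysis (K2CO3 cat., MeOH) gives 3-hydroxy-2-(trimethylsilyl)phenyl trifluoromethanesulfonate F15. Tf2O and pyridine give 5.

## Further compounds

F1 | step 9 | 3-methoxy-4-(methoxymethoxy)-5-[(2-methylbut-3-yn-2-yl)oxy]phenyl formate | COCOc1c(OC)cc(OC=O)cc1OC(C)(C)C#C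
F2 | step 9 | 3-methoxy-4-(methoxymethoxy)-5-[(2-methylbut-3-yn-2-yl)oxy]phenol | COCOc1c(OC)cc(O)cc1OC(C)(C)C#C
F3 | step 9 | 3-methoxy-4-(methoxymethoxy)-5-[(2-methylbut-3-yn-2-yl)oxy]phenyl trifluoromethanesulfonate | COCOc1c(OC)cc(OS(=O)(=O)C(F)(F)F)cc1OC(C)(C)C#C
F4 | step 9 | 7-methoxy-8-(methoxymethoxy)-2,2-dimethyl-2H-chromen-5-yl trifluoromethanesulfonate | COCOc1c(OC)cc(OS(=O)(=O)C(F)(F)F)c2c1OC(C)(C)C=C2
F5 | step 9 | 2-[7-methoxy-8-(methoxymethoxy)-2,2-dimethyl-2H-chromen-5-yl]-4,4,5,5-tetramethyl-1,3,2-dioxaborolane | COCOc1c(OC)cc(B2OC(C)(C)C(C)(C)O2)c2c1OC(C)(C)C=C2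
F6 | step 9 | 1-(2,4-dihydroxyphenyl)ethanone | CC(=O)c1ccc(O)cc1O
F7 | step 9 | 1-[2-hydroxy-4-(methoxymethoxy)phenyl]ethanone | COCOc1ccc(C(C)=O)c(O)c1
F8 | step 9 | (E)-3-(dimethylamino)-1-[2-hydroxy-4-(methoxymethoxy)phenyl]prop-2-en-1-one | COCOc1ccc(C(=O)/C=C/N(C)C)c(O)c1
F9 | step 9 | 3-iodo-7-(methoxymethoxy)-4H-chromen-4-one | COCOc1ccc2c(c1)occ(I)c2=O
F10 | step 8 | [7-methoxy-8-(methoxymethoxy)-2,2-dimethyl-2H-chromen-5-yl]methanol | COCOc1c(OC)cc(CO)c2c1OC(C)(C)C=C2
F11 | step 8 | 5-(chloromethyl)-7-methoxy-8-(methoxymethoxy)-2,2-dimethyl-2H-chromene | COCOc1c(OC)cc(CCl)c2c1OC(C)(C)C=C2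
F12 | step 8 | ethyl 2-[7-methoxy-8-(methoxymethoxy)-2,2-dimethyl-2H-chromen-5-yl]acetate | CCOC(=O)Cc1cc(OC)c(OCOC)c2c1C=CC(C)(C)O2
F13 | step 10 | 7-(methoxymethoxy)-3-[7-methoxy-8-(methoxymethoxy)-2,2-dimethyl-2H-chromen-5-yl]-5-(4,4,5,5-tetramethyl-1,3,2-dioxaborolan-2-yl)-4H-chromen-4-one | COCOc1cc(B2OC(C)(C)C(C)(C)O2)c2c(c1)occ(-c1cc(OC)c(OCOC)c3c1C=CC(C)(C)O3)c2=O
F14 | step 1 | 3-(trimethylsilyloxy)-2-(trimethylsilyl)phenyl trifluoromethanesulfonate | C[Si](C)(C)Oc1cccc(OS(=O)(=O)C(F)(F)F)c1[Si](C)(C)C
F15 | step 1 | 3-hydroxy-2-(trimethylsilyl)phenyl trifluoromethanesulfonate | C[Si](C)(C)c1c(O)cccc1OS(=O)(=O)C(F)(F)F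
A1 | alternative 1 | 5-(tert-butyldimethylsilyloxy)-2-[(8-acetoxy-7-methoxy-2,2-dimethyl-2H-chromen-5-yl)ethynyl]phenyl formate | O=COc1cc(O[Si](C)(C)C(C)(C)C)ccc1C#Cc1cc(OC)c(OC(C)=O)c2c1C=CC(C)(C)O2
A2 | alternative 1 | 5-[7-(tert-butyldimethylsilyloxy)-4-oxo-4H-chromen-3-yl]-7-methoxy-2,2-dimethyl-2H-chromen-8-yl acetate | CC(=O)Oc1c(OC)cc(-c2coc3cc(O[Si](C)(C)C(C)(C)C)ccc3c2=O)c2c1OC(C)(C)C=C2
A3 | alternative 2 | 7-methoxy-2,2-dimethyl-2H-chromen-8-ol | COc1ccc2c(c1O)OC(C)(C)C=C2
A4 | alternative 2 | (E)-3-(dimethylamino)-1-[2-hydroxy-4-(methoxymethoxy)phenyl]prop-2-en-1-one | COCOc1ccc(C(=O)/C=C/N(C)C)c(O)c1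
A5 | alternative 2 | 3-(8-hydroxy-7-methoxy-2,2-dimethyl-2H-chromen-5-yl)-7-(methoxymethoxy)-4H-chromen-4-one | COCOc1ccc2c(c1)occ(-c1cc(OC)c(O)c3c1C=CC(C)(C)O3)c2=O
A6 | alternative 3 | 5-{(Z)-2-[2-iodo-5-(methoxymethoxy)phenoxy]ethenyl}-7-methoxy-8-(methoxymethoxy)-2,2-dimethyl-2H-chromene | COCOc1ccc(I)c(O/C=C\c2cc(OC)c(OCOC)c3c2C=CC(C)(C)O3)c1
A7 | alternative 3 | 7-(methoxymethoxy)-3-[7-methoxy-8-(methoxymethoxy)-2,2-dimethyl-2H-chromen-5-yl]-4H-chromen-4-one | COCOc1ccc2c(c1)occ(-c1cc(OC)c(OCOC)c3c1C=CC(C)(C)O3)c2=O
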